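## Analysis of the target

The target is a daucane sesquiterpenoid ester: a trans-fused bicyclo[5.3.0]decane in which a cyclopentane (C1–C5) shares the C1–C5 bond with a cycloheptenone (C1, C10, C9, C8, C7, C6, C5). Numbering used throughout, also for the corresponding atoms of all intermediates: C1 is the quaternary carbon with the angular methyl, C4 the carbinol carbon with the isopropyl group, C5 the ring-fusion CH, C6 the ester carbon, C8 the methyl-bearing sp2 carbon, C10 the ketone; β is the face of the C1 methyl.

There are four stereocentres, C4–C5–C1 contiguous plus C6. On the cyclopentane the C1 methyl, the C4 hydroxyl and the C5–C6 bond are β, while the isopropyl group, H5 and the C1–C10 bond are α (hence the trans fusion); the C6 ester oxygen is α. C5 sits between two fully substituted carbons, and C1 is a quaternary centre next to the ketone.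

Sensitive groups: the enone C10(=O)–C9=C8 carries the acyloxy group at its δ carbon (C6) with acidic γ hydrogens at C7, so base invites vinylogous elimination; the tertiary C4 alcohol and the phenolic ester limit acid and nucleophiles.

The feature the route is built on: the oxygens at C10 and C6 are 1,5-related across the isoprene-like unit C9=C8(CH3)–C7, which is the relation between the two carbons that hold an ether oxygen before and after a [2,3]-shift. Read this way, C10, C9, C8, C7 and C6 are the carbons of a 4-methyl-3,6-dihydro-2H-pyran whose ring oxygen joins C6 and C10. The remaining atoms (C1 with its methyl, C2, C3, C4 with hydroxyl and isopropyl, C5, C6) are the ten carbons of terpinen-4-ol after ring contraction.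

## Retrosynthetic reasoning

**Ester and C6 (20 ← 19 ← 17 + 18).** The C6–O bond is cut with inversion. The only stereochemical handle near C6 is the β hydroxyl at C4, and it can steer reagents only to the β face. The oxygen is therefore placed β at C6 (17) and inverted while acid 18 is attached. The phenol is unmasked last under weakly basic conditions because of the δ-acyloxy enone.

**C5–H and C6–O (17 ← 16 ← 15).** Both bonds are traced back to the C5=C6 alkene of 15. Forward, the C4 hydroxyl directs epoxidation to the β face (16), and a reductive opening must then put hydrogen on C5 from the α face. That step creates the trans ring fusion.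

**Key disconnection (15 ← 14 ← 11).** The C1–C10 bond is cut and the C6–O bond is re-formed, so the seven-membered carbocycle of 14 becomes the six-membered ether of 11. One isomerisation then delivers the seven-membered ring, the quaternary centre, the oxygen at C10 and the C8=C9 bond in its final place. The configuration of C1 is traced back to C6 of 11, a secondary carbinol centre that is easy to set. Forward, the reaction must deprotonate C10 selectively and rearrange in the [2,3] sense.

**Dihydropyran (11 ← 10 ← 9 ← 8 ← 6).** Cuts at C8=C9 (ring-closing metathesis), O–C10 (O-allylation) and C6–C7 (reagent-controlled 2-methylallylation of aldehyde 6, which sets C6). The silyl group is removed between 8 and 9 because it would migrate to the secondary alkoxide during O-alkylation, and because the free C4 hydroxyl is needed later as the directing group.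

**Ring contraction and chiral pool (6 ← 4 ← 2 ← 1).** The C5=C1 bond is cut (intramolecular aldol condensation of keto aldehyde 4), and the two carbonyls go back to the ring alkene of 1. Compound 1 supplies ten of the fifteen skeletal carbons and the C4 stereocentre with both of its substituents. The silyl ether 2 is needed because the free β-hydroxy aldehyde would undergo retro-aldol cleavage.

## Alternatives that were turned down

**Alternative 1:** the textbook cut at C8=C9 by ring-closing metathesis of the cyclopentane A1, which carries the acryloyl group on C1 and the 2-methylallyl carbinol on C5. The forward key step closes the seven-membered ring but sets no stereocentre. All four centres would have to be built first on a cyclopentane whose C5 lies between two fully substituted carbons. The C1/C5 relation would come from an enolate trapping that cannot tell the methyl from the acyl-bearing substituent. The estimated length is well above that of the chosen route, and the hard part is left to the steps before the key step.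

**Alternative 2:** cut C1–C5 and C8–C9, an intramolecular (4+3) cycloaddition of the oxyallyl cation from chloro ketone A2 (C9–C10–C1) onto its tethered 2-silyloxydiene (C5=C6–C7=C8) to give A3 with both rings formed at once. It was turned down for three reasons. The acyclic tertiary carbinol of A2 has no reliable enantioselective access. The ring fusion and the face of C1 relative to C4 depend on compact versus extended transition states that the substrate does not bias. A3 would still need dehydrogenation at C8–C9 and a stereoselective reduction at C6.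

**Alternative 3:** cut C5–C1 and C5–C6, a Büchner ring expansion in which the carbene carbon of diazoketone A4 (C5) is inserted into the 2,6-dimethoxy-4-methylphenyl ring (C1, C10, C9, C8, C7, C6) to give azulenone A5. The mapping of the seven-membered ring onto the arene is attractive, but A5 is racemic at an epimerisable C5 and offers no handle for absolute control. The angular methyl would have to be added by alkylation of an extended enolate, which favours cis fusion and competes with C7 and C9. The isopropyl addition at C4 would be unguided.

Key step: step 8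

Remark: (S)-(+)-terpinen-4-ol (1) is assumed to be used enantiopure; a commercial lot of lower enantiomeric purity would have to be enriched first, since the route does not correct C4.

## Route

Step 1
Reactants: 1 (S)-(+)-terpinen-4-ol
Product: 2 (S)-triethyl{[4-methyl-1-(propan-2-yl)cyclohex-3-en-1-yl]oxy}silane
Conditions: TESOTf, 2,6-lutidine, CH2Cl2, 0 °C
Reagents that add atoms: triethylsilyl trifluoromethanesulfonate, CC[Si](CC)(CC)OS(=O)(=O)C(F)(F)F
Why: Silylation of a tertiary alcohol with a silyl triflate; the ether prevents retro-aldol cleavage of the β-oxygenated aldehyde formed in step 2 and hemiketal formation with the ketone; no stereocentre is touched.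

Step 2
Reactants: 2 (S)-triethyl{[4-methyl-1-(propan-2-yl)cyclohex-3-en-1-yl]oxy}silane
Product: 4 (S)-6-oxo-3-(propan-2-yl)-3-[(triethylsilyl)oxy]heptanal, via ozonide 3 (not isolated)
Conditions: O3, CH2Cl2, −78 °C; then Me2S, −78 °C to rt
Reagents that add atoms: ozone, [O-][O+]=O
Why: Ozonolysis of the only C=C bond with reductive work-up should give the methyl ketone and the aldehyde; the stereocentre is not involved.

Step 3
Reactants: 4 (S)-6-oxo-3-(propan-2-yl)-3-[(triethylsilyl)oxy]heptanal
Product: 6 (R)-2-methyl-5-(propan-2-yl)-5-[(triethylsilyl)oxy]cyclopent-1-ene-1-carbaldehyde, via aldol adduct 5 (not isolated)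
Conditions: piperidine (cat.), AcOH (cat.), benzene, 80 °C, Dean–Stark
Reagents that add atoms: none
Why: Amine-catalysed intramolecular aldol condensation, the standard ring contraction of p-menthene-derived keto aldehydes: the enamine of the aldehyde attacks the methyl ketone (5-exo) and dehydration gives the tetrasubstituted enal; the silyloxy group is a poor leaving group, so ring closure should outpace β-elimination.

Step 4
Reactants: 6 (R)-2-methyl-5-(propan-2-yl)-5-[(triethylsilyl)oxy]cyclopent-1-ene-1-carbaldehyde
Product: 8 (S)-3-methyl-1-{(R)-2-methyl-5-(propan-2-yl)-5-[(triethylsilyl)oxy]cyclopent-1-en-1-yl}but-3-en-1-ol, via borinate 7 (not isolated)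
Conditions: (−)-Ipc2BOMe, 2-methylallylMgCl, Et2O, −78 °C to rt; then 6, −78 °C; NaOH, H2O2
Reagents that add atoms: 2-methylallylmagnesium chloride, CC(=C)C[Mg]Cl
Why: Reagent-controlled asymmetric allylboration (Brown type) through a closed chair transition state; the borane made from (−)-Ipc2BOMe should give the S carbinol at C6, the sense established for aryl and alkenyl aldehydes, largely independent of the remote C4 centre.

Step 5
Reactants: 8 (S)-3-methyl-1-{(R)-2-methyl-5-(propan-2-yl)-5-[(triethylsilyl)oxy]cyclopent-1-en-1-yl}but-3-en-1-ol
Product: 9 (R)-2-[(S)-1-hydroxy-3-methylbut-3-en-1-yl]-3-methyl-1-(propan-2-yl)cyclopent-2-en-1-ol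
Conditions: TBAF, THF, 0 °C to rt
Reagents that add atoms: none
Why: Fluoride desilylation; it is done here because under the basic O-alkylation of step 6 the silyl group would shift from the tertiary to the secondary oxygen, and the free C4 hydroxyl is the directing group of step 10.

Step 6
Reactants: 9 (R)-2-[(S)-1-hydroxy-3-methylbut-3-en-1-yl]-3-methyl-1-(propan-2-yl)cyclopent-2-en-1-ol
Product: 10 (R)-3-methyl-2-[(S)-3-methyl-1-(prop-2-en-1-yloxy)but-3-en-1-yl]-1-(propan-2-yl)cyclopent-2-en-1-ol
Conditions: NaH (1.1 equiv), allyl bromide, Bu4NI (cat.), THF, 0 °C to rt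
Reagents that add atoms: allyl bromide, C=CCBr
Why: Williamson ether synthesis; with one equivalent of base the secondary alkoxide is alkylated, while the tertiary hydroxyl flanked by the isopropyl group and the ring should react far more slowly; C6 is not touched.

Step 7
Reactants: 10 (R)-3-methyl-2-[(S)-3-methyl-1-(prop-2-en-1-yloxy)but-3-en-1-yl]-1-(propan-2-yl)cyclopent-2-en-1-ol
Product: 11 (R)-3-methyl-2-[(S)-4-methyl-3,6-dihydro-2H-pyran-2-yl]-1-(propan-2-yl)cyclopent-2-en-1-ol
Conditions: RuCl2(=CHPh)(PCy3)(H2IMes) (second-generation Grubbs catalyst, 5 mol%), CH2Cl2, 40 °C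
Reagents that add atoms: none
Why: Ring-closing metathesis of the allyl and 2-methylallyl termini to the trisubstituted alkene of a six-membered cyclic ether with loss of ethylene; the tetrasubstituted cyclopentene is inert to the catalyst.

Step 8
Reactants: 11 (R)-3-methyl-2-[(S)-4-methyl-3,6-dihydro-2H-pyran-2-yl]-1-(propan-2-yl)cyclopent-2-en-1-ol
Product: 14 (1S,4R,10R)-dauca-5,8-diene-4,10-diol [(3R,8R,8aS)-6,8a-dimethyl-3-(propan-2-yl)-1,2,3,5,8,8a-hexahydroazulene-3,8-diol], via dilithio ether 12 (not isolated), via dilithium dialkoxide 13 (not isolated)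
Conditions: s-BuLi (2.3 equiv), THF, −78 to −40 °C; then H2O
Reagents that add atoms: none
Why: Proposed new method: s-BuLi first forms the C4 alkoxide and then removes one of the C10 hydrogens of 11 (the only CH2 that is both allylic and α to the ring oxygen), and the allyl anion 12 should undergo a suprafacial [2,3]-sigmatropic (Wittig) shift across the exocyclic allyl unit O–C6–C5=C1, so that C10 bonds to C1 while the C6–O bond breaks and the ring oxygen ends as the C10 alkoxide of 13. The closest known reactions are the [2,3]-Wittig rearrangement of acyclic bis-allylic ethers, which tolerates a fully substituted alkene terminus and then gives a quaternary carbon, and the [1,2]- and [1,4]-Wittig shifts of lithiated 6-substituted 3,6-dihydro-2H-pyrans, which show that this carbanion forms and that the C6–O bond is the one that breaks; what is untested is the ring-expanding topology with the carbanion inside the ring and the alkene outside it. The seven-membered carbocycle is closed by ring expansion (the six ring atoms minus oxygen plus C5 and C1) through the usual five-membered envelope transition state, which here is bicyclic and resembles an 8-oxabicyclo[3.2.1]octene whose O–C6 bridge bond is breaking; it needs the cyclopentenyl group axial on the half-chair, a small conformational cost. C1 is set by 1,3-chirality transfer from C6: the new bond forms on the alkene face from which oxygen leaves, and because the ring holds C7 syn to C1 only one rotamer about C6–C5 can react, so the 6S ether can deliver C10 only to the α face of C1 (1S, methyl β). C10 is formed 10R with its oxygen pointing back toward C6, again fixed by the bicyclic geometry, and is erased in step 9; the new C5=C6 bond necessarily has C7 cis to C1. The selectivity needed is [2,3] over the [1,2] and [1,4] pathways and C10–H over C6–H deprotonation; the concerted, symmetry-allowed shift at low temperature and the better accessibility of the methylene hydrogens should secure both. The C4 alkoxide lies on the β face, away from the reacting α face.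

Step 9
Reactants: 14 (1S,4R,10R)-dauca-5,8-diene-4,10-diol
Product: 15 (1S,4R)-4-hydroxydauca-5,8-dien-10-one [(3R,8aS)-3-hydroxy-6,8a-dimethyl-3-(propan-2-yl)-2,3,5,8a-tetrahydroazulen-8(1H)-one]
Conditions: Dess–Martin periodinane, pyridine, CH2Cl2, 0 °C to rt
Reagents that add atoms: none
Why: Dess–Martin oxidation of the secondary allylic alcohol gives the C10 enone with C8=C9 already in place; the tertiary alcohol cannot be oxidised, and because C1 bears no hydrogen the C5=C6 bond cannot move into conjugation.

Step 10
Reactants: 15 (1S,4R)-4-hydroxydauca-5,8-dien-10-one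
Product: 16 (1S,4R,5S,6R)-5,6-epoxy-4-hydroxydauc-8-en-10-one (5β,6β-epoxide)
Conditions: VO(acac)2 (5 mol%), t-BuOOH, CH2Cl2, 0 °C
Reagents that add atoms: tert-butyl hydroperoxide, CC(C)(C)OO
Why: Vanadium-catalysed hydroxyl-directed epoxidation of the tertiary allylic alcohol should deliver oxygen to C5=C6 from the face of the C4 hydroxyl (β); the electron-poor enone alkene is not addressed.

Step 11
Reactants: 16 (1S,4R,5S,6R)-5,6-epoxy-4-hydroxydauc-8-en-10-one
Product: 17 (1S,4R,5S,6R)-4,6-dihydroxydauc-8-en-10-one (6β-alcohol, H5 α)
Conditions: Cp2TiCl2 (20 mol%), Mn, 2,4,6-collidine·HCl, 1,4-cyclohexadiene, THF, rt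
Reagents that add atoms: none
Why: Titanocene-mediated reductive epoxide opening: Cp2TiCl (trivalent titanium, formed in situ) cleaves the C5–O bond homolytically to the tertiary C5 radical, which should take a hydrogen atom from 1,4-cyclohexadiene on the α face, anti to the titanium alkoxide at C6 and to the β groups on C1 and C4; this sets H5 α (trans fusion) and leaves the 6β-alcohol.

Step 12
Reactants: 17 (1S,4R,5S,6R)-4,6-dihydroxydauc-8-en-10-one, 18 4-acetoxybenzoic acid
Product: 19 (1S,4R,5S,6S)-4-hydroxy-10-oxodauc-8-en-6-yl 4-acetoxybenzoate
Conditions: PPh3, DIAD, toluene, 0 °C to rt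
Reagents that add atoms: none
Why: Mitsunobu esterification with inversion at C6 should convert the 6β-alcohol into the 6α-ester in the same step that attaches the acid; the tertiary C4 alcohol does not react.

Step 13
Reactants: 19 (1S,4R,5S,6S)-4-hydroxy-10-oxodauc-8-en-6-yl 4-acetoxybenzoate
Product: 20 (1S,4R,5S,6S)-4-hydroxy-10-oxodauc-8-en-6-yl 4-hydroxybenzoate [(3R,3aS,4S,8aS)-3-hydroxy-6,8a-dimethyl-8-oxo-3-(propan-2-yl)-1,2,3,3a,4,5,8,8a-octahydroazulen-4-yl 4-hydroxybenzoate]
Conditions: NH3 (7 M in MeOH), 0 °C
Reagents that add atoms: none
Why: Aminolysis of the aryl acetate, which should be far faster than attack on the hindered secondary benzoate; the weak base and low temperature are chosen to avoid vinylogous elimination of the C6 ester.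

## Compound list

1 | (S)-(+)-terpinen-4-ol | CC1=CC[C@](O)(C(C)C)CC1 | starting material
2 | (S)-triethyl{[4-methyl-1-(propan-2-yl)cyclohex-3-en-1-yl]oxy}silane | CC1=CC[C@](O[Si](CC)(CC)CC)(C(C)C)CC1 | intermediate
3 | secondary ozonide of 2 (S at the silyloxy carbon; new bridgehead centres not defined) | CC12CC[C@@](O[Si](CC)(CC)CC)(C(C)C)CC(OO1)O2 | intermediate (not isolated)
4 | (S)-6-oxo-3-(propan-2-yl)-3-[(triethylsilyl)oxy]heptanal | O=CC[C@](O[Si](CC)(CC)CC)(C(C)C)CCC(C)=O | intermediate
5 | aldol adduct, (5R)-2-hydroxy-2-methyl-5-(propan-2-yl)-5-[(triethylsilyl)oxy]cyclopentane-1-carbaldehyde (new centres not defined) | O=CC1C(C)(O)CC[C@@]1(O[Si](CC)(CC)CC)C(C)C | intermediate (not isolated)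
6 | (R)-2-methyl-5-(propan-2-yl)-5-[(triethylsilyl)oxy]cyclopent-1-ene-1-carbaldehyde | O=CC1=C(C)CC[C@@]1(O[Si](CC)(CC)CC)C(C)C | intermediate
7 | diisopinocampheylborinate of 8 | C=C(C)C[C@H](OB([C@@H]2C[C@@H]3C[C@H]([C@H]2C)C3(C)C)[C@@H]2C[C@@H]3C[C@H]([C@H]2C)C3(C)C)C1=C(C)CC[C@@]1(O[Si](CC)(CC)CC)C(C)C | intermediate (not isolated)
8 | (S)-3-methyl-1-{(R)-2-methyl-5-(propan-2-yl)-5-[(triethylsilyl)oxy]cyclopent-1-en-1-yl}but-3-en-1-ol | C=C(C)C[C@H](O)C1=C(C)CC[C@@]1(O[Si](CC)(CC)CC)C(C)C | intermediate
9 | (R)-2-[(S)-1-hydroxy-3-methylbut-3-en-1-yl]-3-methyl-1-(propan-2-yl)cyclopent-2-en-1-ol | C=C(C)C[C@H](O)C1=C(C)CC[C@@]1(O)C(C)C | intermediate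
10 | (R)-3-methyl-2-[(S)-3-methyl-1-(prop-2-en-1-yloxy)but-3-en-1-yl]-1-(propan-2-yl)cyclopent-2-en-1-ol | C=CCO[C@@H](CC(C)=C)C1=C(C)CC[C@@]1(O)C(C)C | intermediate
11 | (R)-3-methyl-2-[(S)-4-methyl-3,6-dihydro-2H-pyran-2-yl]-1-(propan-2-yl)cyclopent-2-en-1-ol | CC1=CCO[C@@H](C1)C2=C(C)CC[C@@]2(O)C(C)C | intermediate
12 | dilithio ether: lithium alkoxide of 11, lithiated at C10 (C6 of the pyran) | [Li]C1C=C(C)C[C@H](O1)C2=C(C)CC[C@@]2(O[Li])C(C)C | intermediate (not isolated)
13 | dilithium dialkoxide of 14 | CC1=C[C@@H](O[Li])[C@@]2(C)CC[C@@](O[Li])(C(C)C)C2=CC1 | intermediate (not isolated)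
14 | (1S,4R,10R)-dauca-5,8-diene-4,10-diol | CC1=C[C@@H](O)[C@@]2(C)CC[C@@](O)(C(C)C)C2=CC1 | intermediate
15 | (1S,4R)-4-hydroxydauca-5,8-dien-10-one | CC1=CC(=O)[C@@]2(C)CC[C@@](O)(C(C)C)C2=CC1 | intermediate
16 | (1S,4R,5S,6R)-5,6-epoxy-4-hydroxydauc-8-en-10-one | CC1=CC(=O)[C@@]2(C)CC[C@@](O)(C(C)C)[C@]23O[C@@H]3C1 | intermediate
17 | (1S,4R,5S,6R)-4,6-dihydroxydauc-8-en-10-one | CC1=CC(=O)[C@@]2(C)CC[C@@](O)(C(C)C)[C@@H]2[C@H](O)C1 | intermediate
18 | 4-acetoxybenzoic acid | CC(=O)Oc1ccc(cc1)C(O)=O | starting material
19 | (1S,4R,5S,6S)-4-hydroxy-10-oxodauc-8-en-6-yl 4-acetoxybenzoate | CC1=CC(=O)[C@@]2(C)CC[C@@](O)(C(C)C)[C@@H]2[C@@H](OC(=O)c2ccc(OC(C)=O)cc2)C1 | intermediate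
20 | (1S,4R,5S,6S)-4-hydroxy-10-oxodauc-8-en-6-yl 4-hydroxybenzoate | CC1=CC(=O)[C@@]2(C)CC[C@@](O)(C(C)C)[C@@H]2[C@@H](OC(=O)c2ccc(O)cc2)C1 | target

## Step count and least certain steps

Total step count: 13. Longest linear sequence: 13 steps (1 to 20); 18 is a commercial coupling partner.

**Step 8 (key step, proposed new method).** The lithiated ether may take the [1,2]- or [1,4]-Wittig course (ring contraction or cyclopropane formation through radical-pair or ionic pathways) instead of the [2,3]-shift. This becomes more likely if the axial conformer needed to reach the hindered C1 is poorly populated, and deprotonation at C6–H would also divert material. The fallback uses known chemistry, sets out from allyl ether 10 and returns at 15. An acyclic [2,3]-Wittig rearrangement of the bis-allylic ether 10 (n-BuLi, THF, −78 to −30 °C, deprotonation at the O-allyl CH2) should give the triene diol F1. The same C6 to C1 chirality transfer applies, and C7 should end cis to C1 because the other rotamer suffers allylic strain with the C4 substituents. Ring-closing metathesis of the vinyl and 2-methylallyl groups with RuCl2(=CHPh)(PCy3)(H2IMes) should give the dienediol as a mixture of C10 epimers F2. Dess–Martin oxidation converges both epimers on 15.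

**Step 11.** Hydrogen-atom delivery to the wrong face of the C5 radical would give the cis-fused isomer. The radical may also migrate the C10 acyl group (1,2-acyl shift) or revert to the alkene by loss of the titanium oxide. The fallback sets out from diol 14 and returns at 19, and it uses the α-oriented C10 hydroxyl left by the key step. Chlorodimethylsilane and Et3N should silylate the secondary alcohol to the dimethylsilyl ether F3. Intramolecular hydrosilylation with Pt2(dvtms)3 (Karstedt's catalyst) should add Si to C6 and H to C5 from the α face, giving the cyclic siloxane F4. Tamao–Fleming oxidation (KF, KHCO3, H2O2) should give the triol F5 with retention at C6. MnO2 should oxidise only the allylic C10 alcohol to the 6α-alcohol F6. Acylation of F6 with 18 (EDC, DMAP) gives 19.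

**Step 12.** Elimination may win over substitution: the activated C6 oxygen can leave with a C7 hydrogen that is acidified by the enone, giving a conjugated dienone, and backside attack at the hindered C6 is slow. The fallback sets out from 17 and returns at 19. Dess–Martin oxidation should give the 6-ketone F7. Hydroxyl-directed reduction with Me4NBH(OAc)3 (Evans–Saksena conditions) should deliver hydride from the β C4 oxygen to the β face of the carbonyl and give the 6α-alcohol F6. Acylation with 18 (EDC, DMAP) gives 19 with retention.

**Step 4.** Facial control may be eroded by a mismatched pairing of the chiral borane with the C4 centre, or the addition to the hindered aldehyde may be slow. The fallback sets out from 6 and returns at 8. Addition of 2-methylallylmagnesium chloride should give 8 together with its C6 epimer F8. MnO2 oxidation of the mixture should give the ketone F9. Corey–Bakshi–Shibata reduction with (R)-2-methyl-CBS-oxazaborolidine and catecholborane should return the S alcohol 8.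

## Further compounds

F1 | step 8 | (1R,2E,3S)-3-(1-hydroxyprop-2-en-1-yl)-3-methyl-2-(3-methylbut-3-en-1-ylidene)-1-(propan-2-yl)cyclopentan-1-ol, C10 epimers | C=CC(O)[C@@]1(C)CC[C@@](O)(C(C)C)/C1=C/CC(C)=C
F2 | step 8 | (1S,4R)-dauca-5,8-diene-4,10-diol, C10 epimers | CC1=CC(O)[C@@]2(C)CC[C@@](O)(C(C)C)C2=CC1
F3 | step 11 | 10-O-dimethylsilyl ether of 14 | CC1=C[C@@H](O[SiH](C)C)[C@@]2(C)CC[C@@](O)(C(C)C)C2=CC1
F4 | step 11 | cyclic siloxane bridging O10 and C6 (Si α at C6, H5 α) | CC1=C[C@H]2O[Si](C)(C)[C@@H](C1)[C@@H]3[C@]2(C)CC[C@@]3(O)C(C)C
F5 | step 11 | (1S,4R,5S,6S,10R)-dauc-8-ene-4,6,10-triol | CC1=C[C@@H](O)[C@@]2(C)CC[C@@](O)(C(C)C)[C@@H]2[C@@H](O)C1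
F6 | step 11 | (1S,4R,5S,6S)-4,6-dihydroxydauc-8-en-10-one (6α-alcohol) | CC1=CC(=O)[C@@]2(C)CC[C@@](O)(C(C)C)[C@@H]2[C@@H](O)C1
F7 | step 12 | (1S,4R,5R)-4-hydroxydauc-8-ene-6,10-dione | CC1=CC(=O)[C@@]2(C)CC[C@@](O)(C(C)C)[C@@H]2C(=O)C1
F8 | step 4 | (R)-3-methyl-1-{(R)-2-methyl-5-(propan-2-yl)-5-[(triethylsilyl)oxy]cyclopent-1-en-1-yl}but-3-en-1-ol | C=C(C)C[C@@H](O)C1=C(C)CC[C@@]1(O[Si](CC)(CC)CC)C(C)C
F9 | step 4 | (R)-3-methyl-1-{2-methyl-5-(propan-2-yl)-5-[(triethylsilyl)oxy]cyclopent-1-en-1-yl}but-3-en-1-one | C=C(C)CC(=O)C1=C(C)CC[C@@]1(O[Si](CC)(CC)CC)C(C)C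
A1 | alternative 1 | 1-[(1S,2S,3R)-3-hydroxy-2-[(S)-1-hydroxy-3-methylbut-3-en-1-yl]-1-methyl-3-(propan-2-yl)cyclopentyl]prop-2-en-1-one | C=CC(=O)[C@@]1(C)CC[C@@](O)(C(C)C)[C@@H]1[C@@H](O)CC(C)=C
A2 | alternative 2 | (6R)-3-chloro-6-hydroxy-3-methyl-6-(propan-2-yl)-8-[(trimethylsilyl)oxy]undeca-7,9-dien-2-one | CC(=O)C(C)(Cl)CC[C@@](O)(C(C)C)C=C(O[Si](C)(C)C)/C=C/C
A3 | alternative 2 | (1S,4R,5R)-4-hydroxy-6-[(trimethylsilyl)oxy]dauc-6-en-10-one | CC1CC(=O)[C@@]2(C)CC[C@@](O)(C(C)C)[C@@H]2C(O[Si](C)(C)C)=C1
A4 | alternative 3 | 1-diazo-4-(2,6-dimethoxy-4-methylphenyl)butan-2-one | COc1cc(C)cc(OC)c1CCC(=O)C=[N+]=[N-]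
A5 | alternative 3 | 4,8-dimethoxy-6-methyl-3,8a-dihydroazulen-1(2H)-one (racemic) | COC1=CC(C)=CC(OC)=C2CCC(=O)C12
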